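## Structural features

Galbinic acid is a depsidone: benzene rings A and B are joined by an ester and by a diaryl ether, which together close a seven-membered 1,4-dioxepin-5-one, and a five-membered hydroxyphthalide (lactone lactol) is fused to ring B, giving four rings in all. Ring A carries, in order, the lactone carbonyl, a methyl group, a free CH, a phenol, a formyl group and the ether oxygen, so the formyl carbon sits between two oxygens. Ring B is fully substituted: acetoxymethyl, phenol, phthalide carbonyl, lactol carbon, ether oxygen, ester oxygen; the ester oxygen is next to the acetoxymethyl carbon and the ether oxygen next to the lactol carbon. The only stereocentre is the (S)-lactol carbon; it has no stereogenic neighbour and, as a hemiacetal, epimerises in solution through the ring-opened 2-formylbenzoic acid, so its configuration can be fixed only in the crystal. Fragile groups are the benzylic acetate flanked by a phenol and an aryl ester oxygen (ortho-quinone methide once a neighbouring phenoxide forms), the aryl ester of the seven-membered ring, the lactol and its pseudo-ester acetals (opened by amines, hydrazine, alkoxides) and the aldehyde. The real difficulty is ring B: three carbon substituents at three oxidation levels on a hexasubstituted ring, and two adjacent oxygens that must be told apart although acyl groups migrate between them. The key step uses the orsellinate pattern of ring A: lactone carbonyl, alpha carbon, ether-bearing carbon, CH, hydroxyl-bearing carbon, CH, methyl-bearing carbon and methyl form a folded tetraketide. Its first carbonyl is the lactone carbonyl and its second the aryl enol ether carbon, so ring A can be closed last by one C–C bond between the alpha carbon and the methyl-bearing carbon.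

## Logic of the disconnections

28 to 27. No skeletal bond is cut; only the configuration of the lactol carbon is released, because its C–O bonds open and re-form by ring–chain tautomerism. This removes every stereochemical demand from the earlier route. The forward step must select one enantiomer in the solid while the solution racemises.

27 to 24. The bond between ring A and the formyl carbon is cut, and the silyl ether and the methyl acetal are put back on ring B. The formyl carbon lies ortho to the ring A phenol and between two oxygens, the natural site for a phenol-directed formylation. The gain is a ring A with the plain orsellinate pattern. The forward step must prefer the position between the oxygens over the CH next to the methyl group and must not ionise the benzylic acetate.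

24 to 22 (key). The ring A bond between the carbon alpha to the lactone carbonyl and the methyl-bearing carbon is cut, and the last two carbonyls of the chain are masked as a 3-methylisoxazole. Ring A disappears; what remains is a bicyclic ring B lactone with a C4 enol ether chain ending in a heterocycle. The forward step must fold in the aldol sense, not in the Claisen sense or through nitrogen or oxygen attack on the enol ether carbon. A fixed configuration at the methyl acetal carbon of 22 and 24 would not survive the later hydrolysis, so both are carried as racemates, and the ring B phenol is carried as a silyl ether.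

22 to 21. The lactone C–O bond between the side-chain carbonyl and the ring B oxygen para to the phthalide carbonyl is cut. The ester is closed last and on the more acidic phenol, while the vinylogous acyl (enol ether) carbon already sits on the less acidic oxygen, where it is also thermodynamically preferred. The opposite order, ester first, would let the acyl group migrate to the neighbouring phenol through a five-membered orthoester-type intermediate, with the equilibrium on the wrong side. The forward step must lactonise faster than the enol ether can wander through a spiro-ketal.

21 to 20 to 19 and 7. The enol ether C–O bond is cut (oxa-Michael addition of a phenol to the central carbon of an allenoate), together with the tert-butyl ester and the methoxymethyl ether. This joins the two branches by one C–O bond under catalytic base. The demand is a single free phenol that cannot form a quinone methide, which 19 provides.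

19 to 18 to 17. Only protecting-group bonds are cut (O–CH2OMe, two O–Si). The two catechol oxygens are told apart by acidity: the one para to the phthalide carbonyl is alkylated first under amine base. The catechol must be released without a nucleophile that opens the pseudo-ester and without a phenoxide next to the acetoxymethyl group, hence silyl ethers and HF.

17 to 15 to 13. The acetal C–OMe bond, the lactone C–O bond at the benzylic carbon and the benzylic C–OAc bond are cut back to two methyl groups. The methyl groups are differentiated by the neighbouring ester (only that one can lactonise), not by radical selectivity. The forward steps need one bromine per methyl group and a later bromination at the phthalide CH2 only.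

13 to 12 to 11 to 9 to 8. The new aryl C–O bond is cut through an aryl C–CHO bond (formylation at the only free ring position, then aryl migration to oxygen), and the three O–Si bonds are cut. This reaches a commercial benzoate that already holds all ring B carbons. The hydroxyquinol 11 is air-sensitive and must be silylated at once.

7 to 3 and 4, 3 to 1. The allene C=C bond is cut (Wittig reaction of a ketene with stabilised ylide 4) and then the CH2–CO2H bond (lateral lithiation and carboxylation). Both building blocks are commercial; the allenoate must be used fresh.

## Other disconnections considered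

Alternative 1: The cut goes through ring B itself: the bond between the phenol-bearing carbon and the carbon that carries the phthalide carbonyl. In the forward sense the cyclobutenone A1 would be heated, the four-membered ring would open to a dienylketene, and 6π electrocyclisation onto the butenolide alpha carbon followed by enolisation would give the hydroquinone phthalide A2. In its favour, all six ring B substituents arrive differentiated (free hydroxyl at the future ether position, isopropyl ether at the future ester position), set by the order of additions to a squaric ester; on this point it is better than the chosen plan, which spends five protecting-group operations on the same problem. The step is neutral and pericyclic, which is also better than two radical brominations. Against it here: the nucleophile needed to make A1 is a beta-metallated alkoxybutenolide, an awkward vinyl anion. The menthyl acetal configuration cannot reach the lactol any more than a methyl acetal can. Isopropyl and methoxymethyl ethers would later need Lewis acid in the presence of the acetal and a benzylic oxygen. Above all, A2 is only ring B: ring A and the seven-membered ring would still have to be built, by the chosen isoxazole folding or otherwise. In step count to a coupling-ready ring B the two plans are about equal.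

Alternative 2: The cut is the ring A C–O ether bond. In the forward sense the depside A3, with fluorine ortho to both the ester carbonyl and the formyl group, would be treated with base so that the ring B phenoxide displaces fluoride and closes the dioxepinone to A4. In its favour: it is convergent, ring A arrives complete with the formyl group, so no late formylation regiochemistry arises (better than the chosen plan), and the mechanism has no nitrogen or oxygen cyclisation by-paths (also better). Against it: the fluorinated, formylated ring A acid needs its own multi-step synthesis. The phenoxide that must attack carbon sits next to the depside ester, so acyl transfer through a five-membered intermediate competes and would lead to the regioisomeric depsidone; the chosen plan avoids this by making the ether-type bond first. The two methoxymethyl ethers and the acetal must then be removed with acid from the finished, base- and acid-sensitive target. The step count is higher overall, the longest linear sequence about equal.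

Alternative 3: The cut removes two ring A C–C bonds at once. In the forward sense the pyrone-fused dioxepinone A5 would react with an electron-rich ketene acetal across pyrone carbons 3 and 6, and loss of carbon dioxide and methanol would give A6. In its favour: the regiochemistry follows from the pyrone polarisation, two bonds form in one thermal, neutral operation, and no ammonia chemistry is involved; on mechanism it is at least the equal of the chosen plan. Against it: A5 still requires the same differentiation of the two ring B oxygens, so nothing is saved there (equal). The ketene acetal could also add to the aryloxy-bearing pyrone carbon and expel the ring B phenoxide. The product is a ring A methyl ether, whose selective cleavage beside an acetal, a benzylic acetate and two lactones is a serious liability that the chosen plan does not have. The step count is about one higher.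

Key step: step 14

Remark (assumption on the chemistry): the lactol carbon racemises in solution and acetal hydrolysis passes through an oxocarbenium ion, so all acetal intermediates are carried as racemates and "single enantiomer" refers to the crystalline product of step 16.

## Steps

Step 1
Reactants: 1 3,5-dimethylisoxazole
Product: 3 (3-methylisoxazol-5-yl)acetic acid, via lithiated isoxazole 2 (not isolated)
Conditions: n-BuLi, THF, −78 °C; CO2; aq. HCl
Reagents that add atoms: carbon dioxide, O=C=O
Why: Lateral lithiation of 3,5-dimethylisoxazole takes place at the methyl group on the oxygen-bearing ring carbon, and carboxylation of the anion gives the acetic acid.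

Step 2
Reactants: 3 (3-methylisoxazol-5-yl)acetic acid; 4 tert-butyl (triphenylphosphoranylidene)acetate
Product: 7 tert-butyl 4-(3-methylisoxazol-5-yl)buta-2,3-dienoate (racemic allene), via acid chloride 5 (not isolated), via isoxazolyl ketene 6 (not isolated)
Conditions: (COCl)2, DMF (cat.), CH2Cl2, 0 °C → rt; then 4, Et3N, CH2Cl2, 0 °C → rt
Reagents that add atoms: none
Why: Dehydrochlorination of the arylacetyl-type chloride gives a ketene that the stabilised ylide traps in a Wittig reaction at the ketene carbonyl, the standard route to 4-substituted allenoates; the allene axis is formed racemic and is lost in step 11.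

Step 3
Reactants: 8 atraric acid (methyl 2,4-dihydroxy-3,6-dimethylbenzoate)
Product: 9 methyl 5-formyl-2,4-dihydroxy-3,6-dimethylbenzoate
Conditions: Cl2CHOMe, TiCl4, CH2Cl2, 0 °C → rt; aq. HCl
Reagents that add atoms: dichloromethyl methyl ether, COC(Cl)Cl; water, O
Why: Rieche formylation at the only free ring position, which is ortho to one phenol and para to the other.

Step 4
Reactants: 9 methyl 5-formyl-2,4-dihydroxy-3,6-dimethylbenzoate
Product: 11 methyl 2,4,5-trihydroxy-3,6-dimethylbenzoate, via aryl formate 10 (not isolated)
Conditions: 30% H2O2, H2SO4 (cat.), MeOH, 0 °C → rt, argon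
Reagents that add atoms: hydrogen peroxide, OO
Why: Acid-catalysed Dakin oxidation: the electron-rich aryl group with ortho and para hydroxyls migrates to oxygen and the formate is methanolysed in the flask; acid and argon protect the hydroxyquinol from over-oxidation.

Step 5
Reactants: 11 methyl 2,4,5-trihydroxy-3,6-dimethylbenzoate
Product: 12 methyl 4,5-bis(tert-butyldimethylsilyloxy)-2-hydroxy-3,6-dimethylbenzoate
Conditions: TBSCl (2.3 equiv), imidazole, DMF, 0 °C → rt, argon
Reagents that add atoms: tert-butyldimethylsilyl chloride, CC(C)(C)[Si](C)(C)Cl
Why: Silylation of the two catechol hydroxyls; the salicylate hydroxyl, hydrogen-bonded to the ester and flanked by a methyl group, should stay free under chloride and imidazole conditions.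

Step 6
Reactants: 12 methyl 4,5-bis(tert-butyldimethylsilyloxy)-2-hydroxy-3,6-dimethylbenzoate
Product: 13 methyl 4,5-bis(tert-butyldimethylsilyloxy)-3,6-dimethyl-2-(triisopropylsilyloxy)benzoate
Conditions: TIPSOTf, 2,6-lutidine, CH2Cl2, 0 °C → rt
Reagents that add atoms: triisopropylsilyl trifluoromethanesulfonate, CC(C)[Si](C(C)C)(C(C)C)OS(=O)(=O)C(F)(F)F
Why: The silyl triflate overcomes the chelated, hindered phenol; this more robust silyl ether stays on the future ring B phenol until step 15 and blocks quinone methide formation and stray reactions at that oxygen.

Step 7
Reactants: 13 methyl 4,5-bis(tert-butyldimethylsilyloxy)-3,6-dimethyl-2-(triisopropylsilyloxy)benzoate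
Product: 15 6-(acetoxymethyl)-4,5-bis(tert-butyldimethylsilyloxy)-7-(triisopropylsilyloxy)isobenzofuran-1(3H)-one, via bis(bromomethyl) benzoate 14 (not isolated)
Conditions: NBS (2.1 equiv), AIBN, PhCF3, 85 °C; then AgOAc, AcOH, 50 °C
Reagents that add atoms: silver acetate (AgOAc), CC(=O)[O-].[Ag+]
Why: Wohl–Ziegler bromination should stop at one bromine on each doubly ortho-flanked methyl group; on silver-assisted ionisation the bromide next to the ester is captured by the ester carbonyl oxygen (five-membered acyloxonium ion, demethylated by acetate) to give the phthalide, while the other bromide is captured by acetate, so the two methyl groups are differentiated by the ester and not by radical selectivity.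

Step 8
Reactants: 15 6-(acetoxymethyl)-4,5-bis(tert-butyldimethylsilyloxy)-7-(triisopropylsilyloxy)isobenzofuran-1(3H)-one
Product: 17 rac-6-(acetoxymethyl)-3-methoxy-4,5-bis(tert-butyldimethylsilyloxy)-7-(triisopropylsilyloxy)isobenzofuran-1(3H)-one, via 3-bromophthalide 16 (not isolated)
Conditions: NBS (1.05 equiv), AIBN, PhCF3, 85 °C; then MeOH, 2,6-lutidine, 0 °C → rt
Reagents that add atoms: methanol, CO
Why: Radical bromination should choose the phthalide CH2 (benzylic, alpha to oxygen, held coplanar with the ring) over the hindered acetoxymethyl group, and the 3-bromophthalide is solvolysed by methanol through an acyloxocarbenium ion; the acetal carbon is formed racemic on purpose.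

Step 9
Reactants: 17 rac-6-(acetoxymethyl)-3-methoxy-4,5-bis(tert-butyldimethylsilyloxy)-7-(triisopropylsilyloxy)isobenzofuran-1(3H)-one
Product: 18 rac-6-(acetoxymethyl)-4,5-dihydroxy-3-methoxy-7-(triisopropylsilyloxy)isobenzofuran-1(3H)-one
Conditions: HF·pyridine, THF, 0 °C → rt, argon
Reagents that add atoms: none
Why: Acidic fluoride removes the two aryl tert-butyldimethylsilyl ethers well before the more hindered triisopropylsilyl ether, forms no phenoxide next to the acetoxymethyl group and uses no nucleophile that opens the pseudo-ester.

Step 10
Reactants: 18 rac-6-(acetoxymethyl)-4,5-dihydroxy-3-methoxy-7-(triisopropylsilyloxy)isobenzofuran-1(3H)-one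
Product: 19 rac-6-(acetoxymethyl)-4-hydroxy-3-methoxy-5-(methoxymethoxy)-7-(triisopropylsilyloxy)isobenzofuran-1(3H)-one
Conditions: MOMCl (1.1 equiv), iPr2NEt, CH2Cl2, −20 → 0 °C
Reagents that add atoms: chloromethyl methyl ether, COCCl
Why: Under amine base the more acidic catechol hydroxyl, para to the lactone carbonyl, is alkylated first, the usual selectivity of 3,4-dihydroxyaryl carbonyl compounds; an ether is chosen because it cannot migrate to the neighbouring oxygen, and the fast reagent keeps the exposure of the ion pair next to the acetate short.

Step 11
Reactants: 19 rac-6-(acetoxymethyl)-4-hydroxy-3-methoxy-5-(methoxymethoxy)-7-(triisopropylsilyloxy)isobenzofuran-1(3H)-one; 7 tert-butyl 4-(3-methylisoxazol-5-yl)buta-2,3-dienoate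
Product: 20 tert-butyl 3-{[6-(acetoxymethyl)-3-methoxy-5-(methoxymethoxy)-1-oxo-7-(triisopropylsilyloxy)-1,3-dihydroisobenzofuran-4-yl]oxy}-4-(3-methylisoxazol-5-yl)but-2-enoate (racemic acetal; E/Z mixture)
Conditions: 7 (1.3 equiv), Cs2CO3 (0.2 equiv), MeCN, 0 °C → rt
Reagents that add atoms: none
Why: Base-catalysed oxa-Michael addition of the only free phenol to the central allenoate carbon gives the aryl vinyl ether on the oxygen next to the acetal carbon; this phenoxide is meta to the acetoxymethyl carbon and cannot expel acetate.

Step 12
Reactants: 20 tert-butyl 3-{[6-(acetoxymethyl)-3-methoxy-5-(methoxymethoxy)-1-oxo-7-(triisopropylsilyloxy)-1,3-dihydroisobenzofuran-4-yl]oxy}-4-(3-methylisoxazol-5-yl)but-2-enoate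
Product: 21 3-{[6-(acetoxymethyl)-5-hydroxy-3-methoxy-1-oxo-7-(triisopropylsilyloxy)-1,3-dihydroisobenzofuran-4-yl]oxy}-4-(3-methylisoxazol-5-yl)but-2-enoic acid (racemic acetal; E/Z mixture)
Conditions: TFA, CH2Cl2, 1,3-dimethoxybenzene, 0 °C → rt
Reagents that add atoms: none
Why: Anhydrous acid cleaves the tert-butyl ester and the methoxymethyl ether, while the push-pull enol ether, the pseudo-ester acetal, the benzylic acetate and the triisopropylsilyl ether should survive; the arene scavenger takes up the cations.

Step 13
Reactants: 21 3-{[6-(acetoxymethyl)-5-hydroxy-3-methoxy-1-oxo-7-(triisopropylsilyloxy)-1,3-dihydroisobenzofuran-4-yl]oxy}-4-(3-methylisoxazol-5-yl)but-2-enoic acid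
Product: 22 rac-silyl-protected isoxazolylmethyl benzodioxepinone (seven-membered lactone of 21 onto its 5-hydroxyl; ring B with acetoxymethyl; triisopropylsilyloxy; 3-methoxyphthalide; (3-methylisoxazol-5-yl)methyl on the enol ether carbon)
Conditions: DCC, DMAP (0.1 equiv), CH2Cl2 (2 mM), rt
Reagents that add atoms: none
Why: Steglich-type lactonisation of a phenol with an aryl-ether-tethered acid, as used to close depsidone rings; E and Z acids interconvert through the deconjugated tautomer at the doubly activated methylene, and only a cyclisable geometry is consumed.

Step 14
Reactants: 22 rac-silyl-protected isoxazolylmethyl benzodioxepinone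
Product: 24 rac-4-deformylgalbinic acid methyl acetal triisopropylsilyl ether, via enaminone 23 (not isolated)
Conditions: Mo(CO)6 (1.0 equiv), MeCN/H2O (15:1), 80 °C; evaporation; then TFA, CH2Cl2, 0 °C → rt
Reagents that add atoms: none
Why: Mo(CO)6 binds the isoxazole nitrogen and cleaves the N–O bond reductively, water supplying the hydrogens, to give the Z vinylogous amide 23. TFA protonates 23 on oxygen to a hydroxyallyl iminium ion, and the carbon alpha to the lactone carbonyl, the nucleophilic end of the push-pull enol ether, attacks the methyl-bearing iminium carbon. This forms the one new C–C bond and closes ring A in a 6-(enolendo)-exo-trig mode; loss of ammonium and enolisation of the remaining ketone give the phenol. The closest known reactions are the aldol aromatisation of 3,5,7-triketo esters to orsellinates and of enol-ether-locked diketo-dioxinones to resorcylates, with an isoxazole as latent 1,3-diketone. No stereocentre is formed. The Claisen mode would need the enaminone CH between the ketone and the amino-bearing carbon to attack the lactone carbonyl; in acid that carbon is no longer nucleophilic, and in the conjugated tautomer the chain is held trans to the lactone carbonyl across the ring double bond. Protonation also removes the nucleophilicity of nitrogen, which otherwise could attack the enol ether carbon and expel the ring B phenoxide. The silyl ether keeps the ring B phenol and the neighbouring acetate inert during the aqueous reflux.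

Step 15
Reactants: 24 rac-4-deformylgalbinic acid methyl acetal triisopropylsilyl ether
Product: 27 rac-galbinic acid, via silylated formyl acetal 25 (not isolated), via desilylated formyl acetal 26 (not isolated)
Conditions: Cl2CHOMe, TiCl4, CH2Cl2, −20 → 0 °C; then HF·pyridine, THF, rt; then AcOH/H2O (4:1), H2SO4 (cat.), 60 °C
Reagents that add atoms: dichloromethyl methyl ether, COC(Cl)Cl; water, O
Why: Rieche formylation ortho to the ring A titanium phenoxide should go to the carbon between the two oxygens; any silyl or acetal exchange caused by TiCl4 converges in the fluoride and aqueous acid stages, and acetic acid as cosolvent returns the benzylic acetate if it solvolyses; the lactol forms racemic.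

Step 16
Reactants: 27 rac-galbinic acid
Product: 28 (S)-galbinic acid
Conditions: slurry in EtOAc/AcOH (10:1), seed crystals of 28, glass beads, 25 °C; filtration
Reagents that add atoms: none
Why: Proposed new method: in solution the lactol racemises through acid-catalysed opening to the achiral 2-formylbenzoic acid, so if the compound crystallises as a conglomerate, seeding with (S) crystals and grinding should feed the whole batch into the (S) solid, which alone fixes the stereocentre; the closest known reaction type is attrition-enhanced deracemisation and second-order asymmetric transformation of conglomerate-forming compounds with a solution-labile stereocentre.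

## Compound list

1 | 3,5-dimethylisoxazole | Cc1cc(C)on1 | starting material
2 | 5-(lithiomethyl)-3-methylisoxazole (not isolated) | [Li]Cc1cc(C)no1 | intermediate
3 | (3-methylisoxazol-5-yl)acetic acid | OC(=O)Cc1cc(C)no1 | intermediate
4 | tert-butyl (triphenylphosphoranylidene)acetate | CC(C)(C)OC(=O)C=P(c1ccccc1)(c1ccccc1)c1ccccc1 | starting material
5 | (3-methylisoxazol-5-yl)acetyl chloride (not isolated) | O=C(Cl)Cc1cc(C)no1 | intermediate
6 | (3-methylisoxazol-5-yl)ketene (not isolated) | O=C=Cc1cc(C)no1 | intermediate
7 | tert-butyl 4-(3-methylisoxazol-5-yl)buta-2,3-dienoate (racemic) | CC(C)(C)OC(=O)C=C=Cc1cc(C)no1 | intermediate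
8 | atraric acid (methyl 2,4-dihydroxy-3,6-dimethylbenzoate) | COC(=O)c1c(C)cc(O)c(C)c1O | starting material
9 | methyl 5-formyl-2,4-dihydroxy-3,6-dimethylbenzoate | COC(=O)c1c(C)c(C=O)c(O)c(C)c1O | intermediate
10 | methyl 5-(formyloxy)-2,4-dihydroxy-3,6-dimethylbenzoate (not isolated) | COC(=O)c1c(C)c(OC=O)c(O)c(C)c1O | intermediate
11 | methyl 2,4,5-trihydroxy-3,6-dimethylbenzoate | COC(=O)c1c(C)c(O)c(O)c(C)c1O | intermediate
12 | methyl 4,5-bis(tert-butyldimethylsilyloxy)-2-hydroxy-3,6-dimethylbenzoate | COC(=O)c1c(C)c(O[Si](C)(C)C(C)(C)C)c(O[Si](C)(C)C(C)(C)C)c(C)c1O | intermediate
13 | methyl 4,5-bis(tert-butyldimethylsilyloxy)-3,6-dimethyl-2-(triisopropylsilyloxy)benzoate | COC(=O)c1c(C)c(O[Si](C)(C)C(C)(C)C)c(O[Si](C)(C)C(C)(C)C)c(C)c1O[Si](C(C)C)(C(C)C)C(C)C | intermediate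
14 | methyl 3,6-bis(bromomethyl)-4,5-bis(tert-butyldimethylsilyloxy)-2-(triisopropylsilyloxy)benzoate (not isolated) | COC(=O)c1c(CBr)c(O[Si](C)(C)C(C)(C)C)c(O[Si](C)(C)C(C)(C)C)c(CBr)c1O[Si](C(C)C)(C(C)C)C(C)C | intermediate
15 | 6-(acetoxymethyl)-4,5-bis(tert-butyldimethylsilyloxy)-7-(triisopropylsilyloxy)isobenzofuran-1(3H)-one | CC(=O)OCc1c(O[Si](C(C)C)(C(C)C)C(C)C)c2C(=O)OCc2c(O[Si](C)(C)C(C)(C)C)c1O[Si](C)(C)C(C)(C)C | intermediate
16 | rac-6-(acetoxymethyl)-3-bromo-4,5-bis(tert-butyldimethylsilyloxy)-7-(triisopropylsilyloxy)isobenzofuran-1(3H)-one (not isolated) | CC(=O)OCc1c(O[Si](C(C)C)(C(C)C)C(C)C)c2C(=O)OC(Br)c2c(O[Si](C)(C)C(C)(C)C)c1O[Si](C)(C)C(C)(C)C | intermediate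
17 | rac-6-(acetoxymethyl)-3-methoxy-4,5-bis(tert-butyldimethylsilyloxy)-7-(triisopropylsilyloxy)isobenzofuran-1(3H)-one | CC(=O)OCc1c(O[Si](C(C)C)(C(C)C)C(C)C)c2C(=O)OC(OC)c2c(O[Si](C)(C)C(C)(C)C)c1O[Si](C)(C)C(C)(C)C | intermediate
18 | rac-6-(acetoxymethyl)-4,5-dihydroxy-3-methoxy-7-(triisopropylsilyloxy)isobenzofuran-1(3H)-one | CC(=O)OCc1c(O[Si](C(C)C)(C(C)C)C(C)C)c2C(=O)OC(OC)c2c(O)c1O | intermediate
19 | rac-6-(acetoxymethyl)-4-hydroxy-3-methoxy-5-(methoxymethoxy)-7-(triisopropylsilyloxy)isobenzofuran-1(3H)-one | CC(=O)OCc1c(O[Si](C(C)C)(C(C)C)C(C)C)c2C(=O)OC(OC)c2c(O)c1OCOC | intermediate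
20 | tert-butyl 3-{[6-(acetoxymethyl)-3-methoxy-5-(methoxymethoxy)-1-oxo-7-(triisopropylsilyloxy)-1,3-dihydroisobenzofuran-4-yl]oxy}-4-(3-methylisoxazol-5-yl)but-2-enoate (racemic acetal, E/Z mixture) | CC(=O)OCc1c(O[Si](C(C)C)(C(C)C)C(C)C)c2C(=O)OC(OC)c2c(OC(Cc2cc(C)no2)=CC(=O)OC(C)(C)C)c1OCOC | intermediate
21 | 3-{[6-(acetoxymethyl)-5-hydroxy-3-methoxy-1-oxo-7-(triisopropylsilyloxy)-1,3-dihydroisobenzofuran-4-yl]oxy}-4-(3-methylisoxazol-5-yl)but-2-enoic acid (racemic acetal, E/Z mixture) | CC(=O)OCc1c(O[Si](C(C)C)(C(C)C)C(C)C)c2C(=O)OC(OC)c2c(OC(Cc2cc(C)no2)=CC(=O)O)c1O | intermediate
22 | rac-silyl-protected isoxazolylmethyl benzodioxepinone (key-step precursor) | CC(=O)OCc1c(O[Si](C(C)C)(C(C)C)C(C)C)c2c(c3c1OC(=O)C=C(Cc1cc(C)no1)O3)C(OC)OC2=O | intermediate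
23 | Z-enaminone from N–O cleavage of 22 (racemic acetal, not isolated) | CC(=O)OCc1c(O[Si](C(C)C)(C(C)C)C(C)C)c2c(c3c1OC(=O)C=C(CC(=O)/C=C(/C)N)O3)C(OC)OC2=O | intermediate
24 | rac-4-deformylgalbinic acid methyl acetal triisopropylsilyl ether (key-step product) | CC(=O)OCc1c(O[Si](C(C)C)(C(C)C)C(C)C)c2c(c3c1OC(=O)c1c(C)cc(O)cc1O3)C(OC)OC2=O | intermediate
25 | rac-galbinic acid methyl acetal triisopropylsilyl ether (not isolated) | CC(=O)OCc1c(O[Si](C(C)C)(C(C)C)C(C)C)c2c(c3c1OC(=O)c1c(C)cc(O)c(C=O)c1O3)C(OC)OC2=O | intermediate
26 | rac-galbinic acid methyl acetal (not isolated) | CC(=O)OCc1c(O)c2c(c3c1OC(=O)c1c(C)cc(O)c(C=O)c1O3)C(OC)OC2=O | intermediate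
27 | rac-galbinic acid | CC(=O)OCc1c(O)c2c(c3c1OC(=O)c1c(C)cc(O)c(C=O)c1O3)C(O)OC2=O | intermediate
28 | (S)-galbinic acid | CC(=O)OCc1c(O)c2c(c3c1OC(=O)c1c(C)cc(O)c(C=O)c1O3)[C@@H](O)OC2=O | target

## Step count and least certain steps

Total step count: 16. Longest linear sequence: 14 steps (steps 3 to 16, from 8); steps 1 and 2 form the side branch that joins in step 11.

Step 16 (labelled). The racemate may crystallise as a racemic compound and not as a conglomerate, in which case grinding cannot enrich either enantiomer; slow solvolysis of the benzylic acetate in the slurry is a second concern. Fallback with known chemistry: 27 would be resolved by preparative low-temperature chromatography on an immobilised polysaccharide chiral stationary phase with an aprotic eluent, as is done for enantiomers that interconvert slowly. The (S) fractions would be evaporated cold and crystallised at once to give 28; this also supplies the seed crystals. No compound outside the list is made (F0).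

Step 14 (key step). The vinylogous amide nitrogen may attack the enol ether carbon before the acid is added and expel the ring B phenoxide (pyridone formation with opening of the seven-membered ring). After partial hydrolysis the diketone oxygen may do the same (pyranone formation), or the vinylogous carbonate may hydrolyse during the aqueous reflux. Fallback: setting out from 22, the N–O bond would be cleaved as before but the enaminone 23 isolated. Its vinylogous amide would be hydrolysed with dilute aqueous HCl in THF to the free beta-diketone F1. F1 would then be folded under mild base (Et3N, CH2Cl2, then a trace of acid for dehydration), through deprotonation of the methylene between the ketone and the enol ether and aldol attack of the resulting dienolate on the methyl ketone, as in the aromatisation of diketo-dioxinones. This returns to the route at 24.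

Step 7. Over-bromination of a methyl group, oxidation of the electron-rich tris(silyloxy)arene by NBS, or loss of a silyl group during the silver-assisted ionisation may erode the differentiation of the two benzylic carbons. Fallback by lateral lithiation, setting out from 11: the catechol would be protected as methyl 2-hydroxy-4,5-bis(methoxymethoxy)-3,6-dimethylbenzoate F2 (MOMCl, iPr2NEt). The dianion of F2 (LDA, THF, −78 °C) would be hydroxylated at the methyl group ortho to the ester with (camphorsulfonyl)oxaziridine and lactonised to 7-hydroxy-4,5-bis(methoxymethoxy)-6-methylisobenzofuran-1(3H)-one F3. Acidic methanol would give 4,5,7-trihydroxy-6-methylisobenzofuran-1(3H)-one F4, and silylation as in steps 5 and 6 would give the bis(tert-butyldimethylsilyl) ether F5 and then the fully silylated phthalide F6. NBS (2.1 equiv) would brominate the phthalide CH2 and the remaining methyl group to the dibromide F7. Potassium acetate in DMF would give the diacetate F8, and methanol with camphorsulfonic acid would exchange the acylal acetate for methoxide. This returns to the route at 17.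

Step 13. Before the ring closes, the vinylogous acyl group may migrate to the neighbouring free phenol through a spiro-ketal (leading to the regioisomeric dioxepinone), or the E acid may fail to reach a cyclisable geometry. Fallback that uses the spiro-ketal deliberately, setting out from 18: both catechol hydroxyls would be added to allenoate 7 (Cs2CO3, MeCN) to give the spiro-ketal tert-butyl ester F9. TFA would give the spiro-ketal acid F10. Activation as the mixed anhydride with 2,4,6-trichlorobenzoyl chloride, Et3N and DMAP should open the ketal by beta-elimination of the better leaving aryloxide (the oxygen para to the phthalide carbonyl), which is acylated at once in the ion pair. This returns to the route at 22.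

Step 15. Formylation may go to the ring A carbon next to the methyl group (poor regioselectivity), and TiCl4 may ionise the benzylic acetate. Fallback with a different mechanism, setting out from 24: ortho-formylation through the magnesium phenoxide (MgCl2, Et3N, paraformaldehyde, MeCN, reflux), in which the aldehyde carbon is delivered within a magnesium chelate that the neighbouring ether oxygen can join and no strong Lewis acid is present. It returns to the route at 25, followed by the same fluoride and aqueous acid treatment to 27. No compound outside the list is made (F0).

## Further compounds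

F0 | step 16 | none | none
F1 | step 14 | free beta-diketone from hydrolysis of enaminone 23 (racemic acetal) | CC(=O)OCc1c(O[Si](C(C)C)(C(C)C)C(C)C)c2c(c3c1OC(=O)C=C(CC(=O)CC(C)=O)O3)C(OC)OC2=O
F2 | step 7 | methyl 2-hydroxy-4,5-bis(methoxymethoxy)-3,6-dimethylbenzoate | COC(=O)c1c(C)c(OCOC)c(OCOC)c(C)c1O
F3 | step 7 | 7-hydroxy-4,5-bis(methoxymethoxy)-6-methylisobenzofuran-1(3H)-one | Cc1c(O)c2C(=O)OCc2c(OCOC)c1OCOC
F4 | step 7 | 4,5,7-trihydroxy-6-methylisobenzofuran-1(3H)-one | Cc1c(O)c2C(=O)OCc2c(O)c1O
F5 | step 7 | 4,5-bis(tert-butyldimethylsilyloxy)-7-hydroxy-6-methylisobenzofuran-1(3H)-one | Cc1c(O)c2C(=O)OCc2c(O[Si](C)(C)C(C)(C)C)c1O[Si](C)(C)C(C)(C)C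
F6 | step 7 | 4,5-bis(tert-butyldimethylsilyloxy)-6-methyl-7-(triisopropylsilyloxy)isobenzofuran-1(3H)-one | Cc1c(O[Si](C(C)C)(C(C)C)C(C)C)c2C(=O)OCc2c(O[Si](C)(C)C(C)(C)C)c1O[Si](C)(C)C(C)(C)C
F7 | step 7 | rac-3-bromo-6-(bromomethyl)-4,5-bis(tert-butyldimethylsilyloxy)-7-(triisopropylsilyloxy)isobenzofuran-1(3H)-one | BrCc1c(O[Si](C(C)C)(C(C)C)C(C)C)c2C(=O)OC(Br)c2c(O[Si](C)(C)C(C)(C)C)c1O[Si](C)(C)C(C)(C)C
F8 | step 7 | rac-3-acetoxy-6-(acetoxymethyl)-4,5-bis(tert-butyldimethylsilyloxy)-7-(triisopropylsilyloxy)isobenzofuran-1(3H)-one | CC(=O)OCc1c(O[Si](C(C)C)(C(C)C)C(C)C)c2C(=O)OC(OC(C)=O)c2c(O[Si](C)(C)C(C)(C)C)c1O[Si](C)(C)C(C)(C)C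
F9 | step 13 | spiro-ketal (1,3-benzodioxole) tert-butyl ester from 18 and 7 (mixture of diastereomers) | CC(=O)OCc1c(O[Si](C(C)C)(C(C)C)C(C)C)c2C(=O)OC(OC)c2c2OC(Cc3cc(C)no3)(CC(=O)OC(C)(C)C)Oc12
F10 | step 13 | spiro-ketal (1,3-benzodioxole) acetic acid (mixture of diastereomers) | CC(=O)OCc1c(O[Si](C(C)C)(C(C)C)C(C)C)c2C(=O)OC(OC)c2c2OC(Cc3cc(C)no3)(CC(=O)O)Oc12
F0 | step 15 | none | none
A1 | alternative 1 | 4-hydroxy-3-isopropoxy-2-[(methoxymethoxy)methyl]-4-[2-(menthyloxy)-5-oxo-2,5-dihydrofuran-3-yl]cyclobut-2-enone | COCOCC1=C(OC(C)C)C(O)(C1=O)C2=CC(=O)O[C@@H]2O[C@@H]3C[C@H](C)CC[C@H]3C(C)C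
A2 | alternative 1 | ring B hydroquinone phthalide menthyl acetal | COCOCc1c(O)c2c(c(O)c1OC(C)C)[C@@H](O[C@@H]1C[C@H](C)CC[C@H]1C(C)C)OC2=O
A3 | alternative 2 | depside of the ring B catechol phthalide with 2-fluoro-3-formyl-4-(methoxymethoxy)-6-methylbenzoic acid | CC(=O)OCc1c(OCOC)c2c(c(O)c1OC(=O)c1c(C)cc(OCOC)c(C=O)c1F)[C@@H](OC)OC2=O
A4 | alternative 2 | bis(methoxymethyl) galbinic acid methyl acetal | CC(=O)OCc1c(OCOC)c2c(c3c1OC(=O)c1c(C)cc(OCOC)c(C=O)c1O3)[C@@H](OC)OC2=O
A5 | alternative 3 | dioxepinone-fused 5-acyl-4-aryloxy-6-methyl-2-pyrone | CC(=O)OCc1c(O)c2c(c3c1OC(=O)c1c(C)oc(=O)cc1O3)[C@@H](OC)OC2=O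
A6 | alternative 3 | deformyl O-methyl galbinic acid methyl acetal | CC(=O)OCc1c(O)c2c(c3c1OC(=O)c1c(C)cc(OC)cc1O3)[C@@H](OC)OC2=O
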